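The readings are calculated from invented constants.

The flask is closed, so every X charged stays in it in some form. Yet X and G together leave a hidden store, averaging 78.3 % over the readings at 60.0 min and 120 min. G gained per hour between those readings, divided by that store, is 0.135 h⁻¹, the feed constant.

- delta: X 0.14 M; L 1.8 equiv; the very flask that is asked about, followed so far
- flask: X 0.14 M; L 1.80 equiv; time 25 h

delta run (percent of the X charged)

| time / min | G / % | X / % |
|---|---|---|
| 20.0 | 1.0 | 52.7 |
| 40.0 | 3.4 | 28.3 |
| 60.0 | 7.9 | 15.3 |
| 80.0 | 13.0 | 6.7 |
| 90.0 | 13.6 | 6.0 |
| 120 | 18.5 | 1.6 |

(each reading ± 1 percentage point)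

- when, up to 25 h, the flask holds most G
- the amount of G, in percent of the X charged, at that time



Two of us disputed this flask. The first holds that the store simply empties into G. On that view G is “still rising at the end”, so the forecast stands at 25 h and 80 %.

The second reads the gain in G: 5.1 percentage points in 20.0 min, then 5.5 points in 40.0 min. That is weak evidence with a scatter of 1 point, but it hints at a drain on G, with a constant of its own. Control changes hands where drain matches feed. For a store passing through G at fixed constants, the peak share is the feed-to-drain ratio raised to the power one over one minus that ratio. At equal constants this gives 36.8 % at 7.41 h. My estimate, which differs from the forecast, is that equal case; these readings give no size for the drain, and in the formula a slower drain gives a higher, later peak.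

The flask holds most G at 4.06 h, with 29.7 %.

    X → Z (k = 1.90 h⁻¹)
    L → J (k = 1.20 h⁻¹)
    Z + J → G (k = 1.30 M⁻¹ h⁻¹)
    G ⇌ Q (K = 16.0, k = 0.360 h⁻¹)

Without the path from G to Q, the same run peaks at 98.6 % rather than 29.7 %, and there the first view holds; with it, G is the kinetic product beside Q. Taking the forward constant of G to Q, 0.36 h⁻¹, as the drain makes the ratio of the feed constant to it 0.376, and the formula then gives 20.8 % at 4.36 h for this flask. Suppose feed scales with the charge of L: the neighbour flask at 1.10 equiv then has ratio 0.230, which gives a peak of 14.8 %, and the simulation of that flask gives 21.3 %.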